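**Strategy.** The target is opened at the two σ-bonds of its central cyclohexene, C3–C11' and C5–C13': a Diels–Alder union of a dienone half (diene C5=C1–C2=C3) with an α-methylene lactone half of the mirror-image series. Both halves come from one racemic all-cis lactone-fused cyclohexanol, split enzymatically. In the key step the cyclohexanone of the dienophile half becomes seven-membered ring E: trimethylsilyldiazomethane inserts one carbon (C5') between the ketone carbon C1' and the unbranched C6', and silicon locks the C1'=C5' enol position, which is sulfonylated for later Heck attachment of the enone chain. The step exploits ketone C1' flanked by methine C10' and methylene C6'.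

Key step: step 4

**Remark on the chemistry (assumption).** In the target the ring stereocentres C7'/C8'/C10' are the mirror image of C7/C8/C10, so both enantiomers of one bicyclic building block are needed and a resolution wastes nothing.

**Locants.** Each C15 half carries xanthane-type numbers: C1 (ring carbon bearing the chain C2–C3–C4(=O)–C15), C5, C6, C7 (bears C11), C8 (bears the lactone oxygen), C9, C10 (bears methyl C14); C11/C12/C13 are the lactone α-carbon, carbonyl and methylene. Unprimed is the half that keeps its α-methylene lactone; primed is the spiro-lactone half.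
- Ring A: lactone O–C12–C11–C7–C8.
- Ring B: cycloheptane C1, C5–C10.
- Ring C: cyclohexene C1, C2, C3, C11', C13', C5.
- Ring D: spiro lactone C11', C12', O, C8', C7'.
- Ring E: cycloheptene C1', C5'–C10'.

In the benzofuranone intermediates, C5 = C1('), C4 = C6('), C6 = C10('), C3a = C7('), C7a = C8(').

## Route

**Step 1**
Reactants: 1 2-methyl-1,4-benzoquinone; 2 tert-butyl[(1-methoxyethenyl)oxy]dimethylsilane
Product: 4 5-hydroxy-6-methyl-1-benzofuran-2(3H)-one, via silylated hydroquinone ester 3 (not isolated)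
Conditions: MeCN, −20 °C → rt; then TsOH·H2O (1.1 equiv), toluene, 110 °C (−MeOH)
Reagents that add atoms: tert-butyl[(1-methoxyethenyl)oxy]dimethylsilane (2), C=C(OC)O[Si](C)(C)C(C)(C)C
Why: Mukaiyama–Michael addition of the ketene silyl acetal to the unsubstituted C5=C6 bond of the quinone should occur at C5 (para to methyl, β to the more electrophilic C1 carbonyl) and be followed by aromatisation, the silyl transfer to oxygen suppressing redox exchange with unreacted quinone, after which acid cleaves the aryl silyl ether and closes the aryl lactone on the neighbouring phenol.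

**Step 2**
Reactants: 4 5-hydroxy-6-methyl-1-benzofuran-2(3H)-one
Product: 5 rac-(3aR*,5R*,6S*,7aR*)-5-hydroxy-6-methylhexahydro-1-benzofuran-2(3H)-one (all-cis)
Conditions: H2 (50 bar), 5% Rh/Al2O3, EtOAc, rt
Reagents that add atoms: none
Why: Heterogeneous arene hydrogenation on rhodium delivers all six hydrogens from the adsorbed face, so the four new stereocentres (C3a, C5, C6, C7a) should form with all ring hydrogens cis, as a racemate, the lactone staying intact.

**Step 3**
Reactants: 5 rac-(3aR*,5R*,6S*,7aR*)-5-hydroxy-6-methylhexahydro-1-benzofuran-2(3H)-one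
Product: 6 (3aS,6R,7aS)-6-methylhexahydro-1-benzofuran-2,5-dione and 7 (3aR,5R,6S,7aR)-5-hydroxy-6-methylhexahydro-1-benzofuran-2(3H)-one (unreacted enantiomer, recovered)
Conditions: alcohol dehydrogenase (chosen by screening for oxidation of the (5S)-carbinol), NAD+ (cat.), acetone (10 vol%), phosphate buffer pH 7.5, 30 °C, to half conversion
Reagents that add atoms: none
Why: Enzymatic oxidative kinetic resolution by the chosen alcohol dehydrogenase (ketoreductase class run in the oxidative direction, acetone as hydride acceptor) should oxidise only the (5S)-carbinol enantiomer, for which the methyl-bearing C6 is the large substituent, giving ketone 6 and leaving 7 at a neutral pH that does not epimerise C6; an enzyme of the opposite preference would merely exchange which series emerges as ketone.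

**Step 4 (key step)**
Reactants: 6 (3aS,6R,7aS)-6-methylhexahydro-1-benzofuran-2,5-dione; 8 (trimethylsilyl)diazomethane
Product: 11 (3aS,7R,8aS)-7-methyl-2-oxo-3,3a,4,7,8,8a-hexahydro-2H-cyclohepta[b]furan-6-yl nonafluorobutane-1-sulfonate, via α-silyl cycloheptanone 9 (not isolated), via enol silane 10 (not isolated)
Conditions: Me3SiCHN2 (1.3 equiv), Sc(OTf)3 (10 mol%), toluene, 0 °C → rt, then 60 °C; then C4F9SO2F, Bu4N[Ph3SiF2] (5 mol%), THF, 0 °C → rt
Reagents that add atoms: (trimethylsilyl)diazomethane (8), C[Si](C)(C)C=[N+]=[N-]; nonafluorobutane-1-sulfonyl fluoride, O=S(=O)(F)C(F)(F)C(F)(F)C(F)(F)C(F)(F)F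
Why: The scandium Lewis acid activates ketone C1', the diazoalkane adds to it, and loss of N2 is accompanied by a 1,2-shift of the unbranched methylene C6' rather than the methyl-bearing methine C10', giving α-silyl cycloheptanone 9 with silicon on the new carbon C5'; a 1,3-Brook (C→O) silyl shift then gives enol silane 10 with the double bond exactly at C1'=C5', and fluoride-catalysed silicon-to-sulfonyl exchange gives 11. The closest known reaction type is the Lewis-acid-catalysed diazoalkane (Tiffeneau–Demjanov-type) one-carbon homologation of 2-alkylcyclohexanones with trimethylsilyldiazomethane, followed by the established conversion of silyl enol ethers into alkenyl nonaflates. No ring is closed: the six-membered carbocycle is enlarged to ring E (six to seven atoms) by a 1,2-alkyl shift, and lactone ring D stays intact. No stereocentre is created because C5' ends sp2; C7', C8' and C10' are carried over unchanged, C10' being protected from epimerisation because the product is an enol derivative and not a ketone. The step needs regioselective migration (C6' against C10'), secured by the preference of the bulky silyl diazoalkane for shift of the less substituted α-carbon, and it needs to stop after one insertion, secured because the silylated product is no longer a free ketone.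

**Step 5**
Reactants: 11 (3aS,7R,8aS)-7-methyl-2-oxo-3,3a,4,7,8,8a-hexahydro-2H-cyclohepta[b]furan-6-yl nonafluorobutane-1-sulfonate; 12 N,N-dimethylmethyleneiminium iodide (Eschenmoser's salt)
Product: 14 (3R,3aS,7R,8aS)-3-[(dimethylamino)methyl]-7-methyl-2-oxo-3,3a,4,7,8,8a-hexahydro-2H-cyclohepta[b]furan-6-yl nonafluorobutane-1-sulfonate, via lithium enolate 13 (not isolated)
Conditions: LDA (1.1 equiv), THF, −78 °C; then Me2N=CH2 I (1.5 equiv), −78 → 0 °C
Reagents that add atoms: N,N-dimethylmethyleneiminium iodide (12), C=[N+](C)C.[I-]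
Why: Mannich aminomethylation of the lactone enolate (the only acidic site; alkenyl nonaflates tolerate LDA at −78 °C) should place the aminomethyl group on the convex face of the cis-fused bicycle (3R), a centre that is later planarised.

**Step 6**
Reactants: 14 (3R,3aS,7R,8aS)-3-[(dimethylamino)methyl]-7-methyl-2-oxo-3,3a,4,7,8,8a-hexahydro-2H-cyclohepta[b]furan-6-yl nonafluorobutane-1-sulfonate
Product: 16 (3aS,7R,8aS)-7-methyl-3-methylidene-2-oxo-3,3a,4,7,8,8a-hexahydro-2H-cyclohepta[b]furan-6-yl nonafluorobutane-1-sulfonate (dienophile), via ammonium iodide 15 (not isolated)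
Conditions: MeI (10 equiv), CH2Cl2, rt; then aq. NaHCO3, EtOAc, rt
Reagents that add atoms: none
Why: N-Methylation followed by base-induced E1cB (Hofmann-type) loss of trimethylamine from the β-ammonio lactone is the standard way to the α-methylene lactone and creates no stereocentre.

**Step 7**
Reactants: 7 (3aR,5R,6S,7aR)-5-hydroxy-6-methylhexahydro-1-benzofuran-2(3H)-one
Product: 17 (3aR,6S,7aR)-6-methylhexahydro-1-benzofuran-2,5-dione
Conditions: Dess–Martin periodinane, CH2Cl2, 0 °C → rt
Reagents that add atoms: none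
Why: Dess–Martin oxidation of the secondary alcohol is neutral and non-enolising, so the kinetically set all-cis methyl centre C6 next to the new ketone should survive.

**Step 8**
Reactants: 17 (3aR,6S,7aR)-6-methylhexahydro-1-benzofuran-2,5-dione; 8 (trimethylsilyl)diazomethane
Product: 20 (3aR,7S,8aR)-7-methyl-2-oxo-3,3a,4,7,8,8a-hexahydro-2H-cyclohepta[b]furan-6-yl nonafluorobutane-1-sulfonate, via α-silyl cycloheptanone 18 (not isolated), via enol silane 19 (not isolated)
Conditions: Me3SiCHN2 (1.3 equiv), Sc(OTf)3 (10 mol%), toluene, 0 °C → rt, then 60 °C; then C4F9SO2F, Bu4N[Ph3SiF2] (5 mol%), THF, 0 °C → rt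
Reagents that add atoms: (trimethylsilyl)diazomethane (8), C[Si](C)(C)C=[N+]=[N-]; nonafluorobutane-1-sulfonyl fluoride, O=S(=O)(F)C(F)(F)C(F)(F)C(F)(F)C(F)(F)F
Why: The same Lewis-acid-catalysed diazoalkane ring homologation, Brook shift and sulfonylation as in step 4, here in the mirror-image series, inserts C5 between C1 and C6 and builds ring B with the C1=C5 enol sulfonate without touching a stereocentre.

**Step 9**
Reactants: 20 (3aR,7S,8aR)-7-methyl-2-oxo-3,3a,4,7,8,8a-hexahydro-2H-cyclohepta[b]furan-6-yl nonafluorobutane-1-sulfonate; 12 N,N-dimethylmethyleneiminium iodide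
Product: 22 (3S,3aR,7S,8aR)-3-[(dimethylamino)methyl]-7-methyl-2-oxo-3,3a,4,7,8,8a-hexahydro-2H-cyclohepta[b]furan-6-yl nonafluorobutane-1-sulfonate, via lithium enolate 21 (not isolated)
Conditions: LDA (1.1 equiv), THF, −78 °C; then Me2N=CH2 I (1.5 equiv), −78 → 0 °C
Reagents that add atoms: N,N-dimethylmethyleneiminium iodide (12), C=[N+](C)C.[I-]
Why: Mannich aminomethylation of the lactone enolate from the convex face (3S) installs C13 in masked form, so that this half carries no dienophile until the last step.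

**Step 10**
Reactants: 22 (3S,3aR,7S,8aR)-3-[(dimethylamino)methyl]-7-methyl-2-oxo-3,3a,4,7,8,8a-hexahydro-2H-cyclohepta[b]furan-6-yl nonafluorobutane-1-sulfonate; 23 but-3-en-2-one (methyl vinyl ketone)
Product: 24 (3S,3aR,7S,8aR)-3-[(dimethylamino)methyl]-7-methyl-6-[(1E)-3-oxobut-1-en-1-yl]-3,3a,4,7,8,8a-hexahydro-2H-cyclohepta[b]furan-2-one (diene)
Conditions: 23 (3 equiv), Pd(OAc)2 (5 mol%), PPh3 (10 mol%), NaHCO3, DMF, 60 °C
Reagents that add atoms: but-3-en-2-one (23), C=CC(C)=O
Why: Mizoroki–Heck coupling of the alkenyl nonaflate with the enone (oxidative addition to zerovalent palladium, syn insertion, syn β-hydride elimination) should give the E-dienone C5=C1–C2=C3–C4(=O), the tertiary amine and lactone being inert.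

**Step 11**
Reactants: 24 (diene, 1 equiv); 16 (dienophile, 1.5 equiv)
Product: 25 cycloadduct: ring C formed with C1=C2, acetyl on C3, H-3 cis to H-5, spiro centre C11' with the lactone carbonyl C12' cis to H-5; unprimed half still carries CH2NMe2 on C11 and primed half the nonaflate on C1'
Conditions: toluene (3 M), BHT (cat.), 85 °C, argon, dark
Reagents that add atoms: none
Why: Thermal Diels–Alder reaction of the only diene present (C5=C1–C2=C3 of 24, whose own methylene lactone is masked) with the only dienophile present (C11'=C13' of 16, which has no diene) should give the ortho regioisomer (C3–C11', C5–C13'), with C11' set by attack on the convex face of the cis-fused lactone in the carbonyl-exo mode usual for α-methylene-γ-butyrolactones, C5 set by addition to the diene face away from the ring hydrogens H-7, H-8 and H-10, and C3 set suprafacially from the E-alkene.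

**Step 12**
Reactants: 25 cycloadduct
Product: 27 C1-hydroxy C2=C3 enone (1-OH trans to H-5) with CH2NMe2 on C11 and nonaflate on C1', via C1 hydroperoxide 26 (not isolated)
Conditions: O2 (1 atm), DBU (1.5 equiv), P(OEt)3 (2 equiv), MeCN, 0 °C
Reagents that add atoms: dioxygen, O=O
Why: Base-mediated γ-autoxidation of the β,γ-unsaturated ketone: the extended dienolate (deprotonation at the doubly activated C3–H) should capture O2 at C1, because C3 is shielded by the adjacent spiro centre, by axial approach anti to the pseudoaxial H-5 (the course known for γ-oxygenation of ring-fused β,γ-enones at a ring-fusion carbon), and the hydroperoxide is reduced in situ by the phosphite.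

**Step 13**
Reactants: 27 C1-hydroxy enone nonaflate; 23 but-3-en-2-one
Product: 28 13-(dimethylamino)-11,13-dihydro derivative of the target
Conditions: 23 (3 equiv), Pd(OAc)2 (5 mol%), PPh3 (10 mol%), NaHCO3, DMF, 60 °C
Reagents that add atoms: but-3-en-2-one (23), C=CC(C)=O
Why: A second Mizoroki–Heck coupling at the C1' nonaflate installs the E-configured enone chain on ring E, which could not be present earlier because it would have made the dienophile half a diene.

**Step 14**
Reactants: 28 13-(dimethylamino)-11,13-dihydro derivative of the target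
Product: 30 CNP0168949.2 (target), via ammonium iodide 29 (not isolated)
Conditions: MeI (10 equiv), CH2Cl2, rt; then aq. NaHCO3, EtOAc, rt
Reagents that add atoms: none
Why: Chemoselective N-methylation and E1cB elimination of trimethylamine unmask the C11=C13 methylene of ring A under conditions that leave the tertiary alcohol, the enone and the dienone untouched.

## Compound list

1 | 2-methyl-1,4-benzoquinone | CC1=CC(=O)C=CC1=O | starting material
2 | tert-butyl[(1-methoxyethenyl)oxy]dimethylsilane | C=C(OC)O[Si](C)(C)C(C)(C)C | starting material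
3 | methyl 2-[5-(tert-butyldimethylsilyloxy)-2-hydroxy-4-methylphenyl]acetate | COC(=O)Cc1cc(O[Si](C)(C)C(C)(C)C)c(C)cc1O | intermediate (not isolated)
4 | 5-hydroxy-6-methyl-1-benzofuran-2(3H)-one | O=C1Cc2cc(O)c(C)cc2O1 | intermediate
5 | rac-(3aR*,5R*,6S*,7aR*)-5-hydroxy-6-methylhexahydro-1-benzofuran-2(3H)-one, all-cis racemate (both enantiomers written) | C1C(=O)O[C@@H]2C[C@H](C)[C@H](O)C[C@H]12.C1C(=O)O[C@H]2C[C@@H](C)[C@@H](O)C[C@@H]12 | intermediate
6 | (3aS,6R,7aS)-6-methylhexahydro-1-benzofuran-2,5-dione | C1C(=O)O[C@H]2C[C@@H](C)C(=O)C[C@@H]12 | intermediate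
7 | (3aR,5R,6S,7aR)-5-hydroxy-6-methylhexahydro-1-benzofuran-2(3H)-one | C1C(=O)O[C@@H]2C[C@H](C)[C@H](O)C[C@H]12 | intermediate
8 | (trimethylsilyl)diazomethane | C[Si](C)(C)C=[N+]=[N-] | starting material
9 | 7-methyl-5-(trimethylsilyl)hexahydro-2H-cyclohepta[b]furan-2,6(3H)-dione, ring stereocentres as in 6, epimers at the silicon-bearing carbon | C1C(=O)O[C@H]2C[C@@H](C)C(=O)C([Si](C)(C)C)C[C@@H]12 | intermediate (not isolated)
10 | (3aS,7R,8aS)-7-methyl-6-(trimethylsilyloxy)-3,3a,4,7,8,8a-hexahydro-2H-cyclohepta[b]furan-2-one | C1C(=O)O[C@H]2C[C@@H](C)C(O[Si](C)(C)C)=CC[C@@H]12 | intermediate (not isolated)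
11 | (3aS,7R,8aS)-7-methyl-2-oxo-3,3a,4,7,8,8a-hexahydro-2H-cyclohepta[b]furan-6-yl nonafluorobutane-1-sulfonate | C1C(=O)O[C@H]2C[C@@H](C)C(OS(=O)(=O)C(F)(F)C(F)(F)C(F)(F)C(F)(F)F)=CC[C@@H]12 | intermediate
12 | N,N-dimethylmethyleneiminium iodide (Eschenmoser's salt) | C=[N+](C)C.[I-] | starting material
13 | lithium enolate of 11 | C1=C([O-])O[C@H]2C[C@@H](C)C(OS(=O)(=O)C(F)(F)C(F)(F)C(F)(F)C(F)(F)F)=CC[C@@H]12.[Li+] | intermediate (not isolated)
14 | (3R,3aS,7R,8aS)-3-[(dimethylamino)methyl]-7-methyl-2-oxo-3,3a,4,7,8,8a-hexahydro-2H-cyclohepta[b]furan-6-yl nonafluorobutane-1-sulfonate | CN(C)C[C@@H]1C(=O)O[C@H]2C[C@@H](C)C(OS(=O)(=O)C(F)(F)C(F)(F)C(F)(F)C(F)(F)F)=CC[C@@H]12 | intermediate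
15 | trimethylammonium iodide of 14 | C[N+](C)(C)C[C@@H]1C(=O)O[C@H]2C[C@@H](C)C(OS(=O)(=O)C(F)(F)C(F)(F)C(F)(F)C(F)(F)F)=CC[C@@H]12.[I-] | intermediate (not isolated)
16 | (3aS,7R,8aS)-7-methyl-3-methylidene-2-oxo-3,3a,4,7,8,8a-hexahydro-2H-cyclohepta[b]furan-6-yl nonafluorobutane-1-sulfonate | C=C1C(=O)O[C@H]2C[C@@H](C)C(OS(=O)(=O)C(F)(F)C(F)(F)C(F)(F)C(F)(F)F)=CC[C@@H]12 | intermediate
17 | (3aR,6S,7aR)-6-methylhexahydro-1-benzofuran-2,5-dione | C1C(=O)O[C@@H]2C[C@H](C)C(=O)C[C@H]12 | intermediate
18 | 7-methyl-5-(trimethylsilyl)hexahydro-2H-cyclohepta[b]furan-2,6(3H)-dione, ring stereocentres as in 17, epimers at the silicon-bearing carbon | C1C(=O)O[C@@H]2C[C@H](C)C(=O)C([Si](C)(C)C)C[C@H]12 | intermediate (not isolated)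
19 | (3aR,7S,8aR)-7-methyl-6-(trimethylsilyloxy)-3,3a,4,7,8,8a-hexahydro-2H-cyclohepta[b]furan-2-one | C1C(=O)O[C@@H]2C[C@H](C)C(O[Si](C)(C)C)=CC[C@H]12 | intermediate (not isolated)
20 | (3aR,7S,8aR)-7-methyl-2-oxo-3,3a,4,7,8,8a-hexahydro-2H-cyclohepta[b]furan-6-yl nonafluorobutane-1-sulfonate | C1C(=O)O[C@@H]2C[C@H](C)C(OS(=O)(=O)C(F)(F)C(F)(F)C(F)(F)C(F)(F)F)=CC[C@H]12 | intermediate
21 | lithium enolate of 20 | C1=C([O-])O[C@@H]2C[C@H](C)C(OS(=O)(=O)C(F)(F)C(F)(F)C(F)(F)C(F)(F)F)=CC[C@H]12.[Li+] | intermediate (not isolated)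
22 | (3S,3aR,7S,8aR)-3-[(dimethylamino)methyl]-7-methyl-2-oxo-3,3a,4,7,8,8a-hexahydro-2H-cyclohepta[b]furan-6-yl nonafluorobutane-1-sulfonate | CN(C)C[C@H]1C(=O)O[C@@H]2C[C@H](C)C(OS(=O)(=O)C(F)(F)C(F)(F)C(F)(F)C(F)(F)F)=CC[C@H]12 | intermediate
23 | but-3-en-2-one (methyl vinyl ketone) | C=CC(C)=O | starting material
24 | (3S,3aR,7S,8aR)-3-[(dimethylamino)methyl]-7-methyl-6-[(1E)-3-oxobut-1-en-1-yl]-3,3a,4,7,8,8a-hexahydro-2H-cyclohepta[b]furan-2-one | CN(C)C[C@H]1C(=O)O[C@@H]2C[C@H](C)C(/C=C/C(C)=O)=CC[C@H]12 | intermediate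
25 | Diels–Alder adduct of 24 and 16 (C1=C2, acetyl on C3, H-3 cis to H-5, C12' carbonyl cis to H-5, CH2NMe2 on C11, nonaflate on C1') | CN(C)C[C@H]1C(=O)O[C@@H]2C[C@H](C)C3=C[C@H](C(C)=O)[C@]4(C[C@@H]3C[C@H]12)C(=O)O[C@H]1C[C@@H](C)C(OS(=O)(=O)C(F)(F)C(F)(F)C(F)(F)C(F)(F)F)=CC[C@H]14 | intermediate
26 | C1 hydroperoxide of the C2=C3 enone (OOH trans to H-5) | CN(C)C[C@H]1C(=O)O[C@@H]2C[C@H](C)[C@@]3(OO)C=C(C(C)=O)[C@]4(C[C@@H]3C[C@H]12)C(=O)O[C@H]1C[C@@H](C)C(OS(=O)(=O)C(F)(F)C(F)(F)C(F)(F)C(F)(F)F)=CC[C@H]14 | intermediate (not isolated)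
27 | C1-hydroxy C2=C3 enone (OH trans to H-5), CH2NMe2 on C11, nonaflate on C1' | CN(C)C[C@H]1C(=O)O[C@@H]2C[C@H](C)[C@@]3(O)C=C(C(C)=O)[C@]4(C[C@@H]3C[C@H]12)C(=O)O[C@H]1C[C@@H](C)C(OS(=O)(=O)C(F)(F)C(F)(F)C(F)(F)C(F)(F)F)=CC[C@H]14 | intermediate
28 | 13-(dimethylamino)-11,13-dihydro derivative of the target | CN(C)C[C@H]1C(=O)O[C@@H]2C[C@H](C)[C@@]3(O)C=C(C(C)=O)[C@]4(C[C@@H]3C[C@H]12)C(=O)O[C@H]1C[C@@H](C)C(/C=C/C(C)=O)=CC[C@H]14 | intermediate
29 | trimethylammonium iodide of 28 | C[N+](C)(C)C[C@H]1C(=O)O[C@@H]2C[C@H](C)[C@@]3(O)C=C(C(C)=O)[C@]4(C[C@@H]3C[C@H]12)C(=O)O[C@H]1C[C@@H](C)C(/C=C/C(C)=O)=CC[C@H]14.[I-] | intermediate (not isolated)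
30 | CNP0168949.2 | C=C1C(=O)O[C@@H]2C[C@H](C)[C@@]3(O)C=C(C(C)=O)[C@]4(C[C@@H]3C[C@H]12)C(=O)O[C@H]1C[C@@H](C)C(/C=C/C(C)=O)=CC[C@H]14 | target

## Summary

Total step count: 14.
Longest linear sequence: 11 steps (1, 2, 3, 7, 8, 9, 10, 11, 12, 13, 14).

**Steps most likely to fail**

Step 11. The union of two electron-poor partners may be slow. During prolonged heating the masked lactone of 24 may lose dimethylamine, which would let the diene half add to itself, and face or exo control between the mirror-image partners may be incomplete. Fallback without the mask, setting out from 24 and returning at 30: methylation and elimination (MeI, then NaHCO3) would pass through the trimethylammonium iodide of 24 F1 to natural-series 8-epi-xanthatin F2. F2 would be combined with a threefold excess of 16 (recoverable), if need be at 10–12 kbar and room temperature, so that its free methylene lactone is outcompeted, giving the cycloadduct with free methylene lactone F3. Oxygenation as in step 12 would lead through the C1 hydroperoxide F4 to the C1-hydroxy enone nonaflate F5, and Heck coupling of F5 with 23 would give 30 directly.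

Step 12. Oxygen may be captured on the wrong face of C1 or at C3, or the ketone may only isomerise into conjugation. Fallback by two-electron oxidation of an isolated dienol ether (vinylogous Rubottom oxidation), setting out from 25 and returning at 27: TBSOTf and Et3N would give the tert-butyldimethylsilyl dienol ether of 25 F6 (C1=C2–C3=C4–OSi, enol ether geometry immaterial). With the amine protected as its trifluoroacetate salt, dimethyldioxirane would epoxidise the terminal C1=C2 bond, and fluoride work-up would open it to 27.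

Step 2. All-cis delivery may be eroded through the cyclohexanone tautomer of the half-reduced phenol, and the aryl–oxygen bonds may undergo hydrogenolysis. Fallback through a silyl ether that cannot tautomerise, setting out from 4 and returning at 5: TBSCl and imidazole would give 5-(tert-butyldimethylsilyloxy)-6-methyl-1-benzofuran-2(3H)-one F7. Hydrogenation with the cis-selective carbene complex [Rh(COD)(CAAC)Cl] on silica (H2, 50 bar, hexane) would give the racemic all-cis silyl ether F8, and Bu4NF would release 5.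

## Further compounds

F1 | step 11 | trimethylammonium iodide of 24 (not isolated) | C[N+](C)(C)C[C@H]1C(=O)O[C@@H]2C[C@H](C)C(/C=C/C(C)=O)=CC[C@H]12.[I-]
F2 | step 11 | 8-epi-xanthatin, (3aR,7S,8aR)-7-methyl-3-methylidene-6-[(1E)-3-oxobut-1-en-1-yl]-3,3a,4,7,8,8a-hexahydro-2H-cyclohepta[b]furan-2-one | C=C1C(=O)O[C@@H]2C[C@H](C)C(/C=C/C(C)=O)=CC[C@H]12
F3 | step 11 | cycloadduct of F2 and 16 with free methylene lactone | C=C1C(=O)O[C@@H]2C[C@H](C)C3=C[C@H](C(C)=O)[C@]4(C[C@@H]3C[C@H]12)C(=O)O[C@H]1C[C@@H](C)C(OS(=O)(=O)C(F)(F)C(F)(F)C(F)(F)C(F)(F)F)=CC[C@H]14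
F4 | step 11 | C1 hydroperoxide derived from F3 (not isolated) | C=C1C(=O)O[C@@H]2C[C@H](C)[C@@]3(OO)C=C(C(C)=O)[C@]4(C[C@@H]3C[C@H]12)C(=O)O[C@H]1C[C@@H](C)C(OS(=O)(=O)C(F)(F)C(F)(F)C(F)(F)C(F)(F)F)=CC[C@H]14
F5 | step 11 | C1-hydroxy enone nonaflate with free methylene lactone | C=C1C(=O)O[C@@H]2C[C@H](C)[C@@]3(O)C=C(C(C)=O)[C@]4(C[C@@H]3C[C@H]12)C(=O)O[C@H]1C[C@@H](C)C(OS(=O)(=O)C(F)(F)C(F)(F)C(F)(F)C(F)(F)F)=CC[C@H]14
F6 | step 12 | tert-butyldimethylsilyl dienol ether of 25 | CN(C)C[C@H]1C(=O)O[C@@H]2C[C@H](C)C3=CC(=C(C)O[Si](C)(C)C(C)(C)C)[C@]4(C[C@@H]3C[C@H]12)C(=O)O[C@H]1C[C@@H](C)C(OS(=O)(=O)C(F)(F)C(F)(F)C(F)(F)C(F)(F)F)=CC[C@H]14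
F7 | step 2 | 5-(tert-butyldimethylsilyloxy)-6-methyl-1-benzofuran-2(3H)-one | O=C1Cc2cc(O[Si](C)(C)C(C)(C)C)c(C)cc2O1
F8 | step 2 | rac-(3aR*,5R*,6S*,7aR*)-5-(tert-butyldimethylsilyloxy)-6-methylhexahydro-1-benzofuran-2(3H)-one (both enantiomers written) | C1C(=O)O[C@@H]2C[C@H](C)[C@H](O[Si](C)(C)C(C)(C)C)C[C@H]12.C1C(=O)O[C@H]2C[C@@H](C)[C@@H](O[Si](C)(C)C(C)(C)C)C[C@@H]12
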